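**Retrosynthetic overview**
1. Target 17 comes from 16 by fluoride removal of four TIPS ethers (rings B and C).
2. The dihydrofuran ring is the only ring formed. It is closed last through the O1–C2 bond by a catalytic enantioselective protonation/oxa-cyclisation of triarylethylene triol 15, which sets C3 and C2.
3. 15 comes from 13 by non-acidic MOM removal; 13 comes from a Heck reaction of 1,1-diarylethylene 12 with ring C bromide 8.
4. 12 comes from lithiation of tris-MOM isorhapontigenin 4 between its two OMOM groups, addition to ring B ketone 6 and dehydration; 4 comes from a Heck reaction of 5-bromoresorcinol 1 with 4-vinylguaiacol 2.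
5. Rings A to D are bought as arenes. Ring A is the benzo ring, ring B the 3,5-dioxygenated aryl on C3, ring C the 2,4-dioxygenated aryl on C2, ring D the guaiacyl ring.

Assumption: the target is (2S,3S), 2,3-trans; the sense of induction of the new step 8 cannot be predicted, so the catalyst antipode that gives (2S,3S) is fixed by one test run.

Abbreviations: MOM = methoxymethyl; TIPS = triisopropylsilyl; Burgess reagent = methyl N-(triethylammoniosulfonyl)carbamate; IDPi = imidodiphosphorimidate Brønsted acid built from two like-configured 3,3'-bis[3,5-bis(trifluoromethyl)phenyl]-1,1'-bi-2-naphthol units and two N-triflyl groups.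

**Step 1**
Reactants: 1 5-bromobenzene-1,3-diol; 2 2-methoxy-4-vinylphenol
Product: 3 isorhapontigenin
Conditions: Pd(OAc)2 (2 mol%), P(o-tol)3 (6 mol%), Et3N, DMF, 100 °C, dark
Reagents that add atoms: none
Why: Mizoroki–Heck arylation at the terminal alkene carbon followed by syn β-hydride elimination gives the E-stilbene, and free phenols are tolerated with an amine base.

**Step 2**
Reactants: 3 isorhapontigenin
Product: 4 tris-MOM isorhapontigenin
Conditions: MOMCl (4 equiv), i-Pr2NEt, CH2Cl2, 0 °C to rt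
Reagents that add atoms: chloromethyl methyl ether (MOMCl), COCCl
Why: Williamson-type O-alkylation of all three phenols gives MOM ethers that direct the later lithiation and can be removed without acid.

**Step 3**
Reactants: 5 1-(3,5-dihydroxyphenyl)ethan-1-one
Product: 6 1-[3,5-bis(triisopropylsilyloxy)phenyl]ethan-1-one
Conditions: TIPSCl (2.3 equiv), imidazole, DMF, rt
Reagents that add atoms: chlorotriisopropylsilane (TIPSCl), CC(C)[Si](Cl)(C(C)C)C(C)C
Why: Imidazole-promoted O-silylation; aryl TIPS ethers survive organometallics, palladium catalysis and Brønsted acid and are cleaved by fluoride at the end.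

**Step 4**
Reactants: 7 4-bromobenzene-1,3-diol
Product: 8 1-bromo-2,4-bis(triisopropylsilyloxy)benzene
Conditions: TIPSCl (2.4 equiv), imidazole, DMF, rt to 40 °C
Reagents that add atoms: chlorotriisopropylsilane (TIPSCl), CC(C)[Si](Cl)(C(C)C)C(C)C
Why: O-silylation as in step 3; the bulky TIPS groups later keep the ring C oxygens from acting as nucleophiles.

**Step 5**
Reactants: 4 tris-MOM isorhapontigenin; 6 1-[3,5-bis(triisopropylsilyloxy)phenyl]ethan-1-one
Product: 12 1,1-diarylethylene (ring A and ring B on the same alkene carbon), via aryllithium 9 (not isolated), via arylcerium dichloride 10 (not isolated), via tertiary alcohol 11 (not isolated)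
Conditions: 4, n-BuLi (1.05 equiv), TMEDA, THF, −40 °C; anhydrous CeCl3, −78 °C; 6, −78 to 0 °C; aq NH4Cl; crude 11, Burgess reagent, THF, 50 °C
Reagents that add atoms: none
Why: Directed ortho-metalation occurs at the ring A carbon flanked by two OMOM groups, the weakly basic organocerium adds 1,2 to the enolisable ketone, and Burgess syn-elimination can only use the methyl hydrogens, so the racemic carbinol centre of 11 is erased in 12.

**Step 6**
Reactants: 12 1,1-diarylethylene; 8 1-bromo-2,4-bis(triisopropylsilyloxy)benzene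
Product: 13 MOM-protected triarylethylene (E/Z mixture at the new trisubstituted alkene)
Conditions: Pd2(dba)3 (2.5 mol%), [HP(t-Bu)3]BF4 (10 mol%), Cy2NMe, dioxane, 90 °C, dark
Reagents that add atoms: none
Why: Mizoroki–Heck reaction with a zerovalent palladium/P(t-Bu)3 catalyst places ring C on the unsubstituted CH2 terminus and β-hydride elimination gives the triarylethylene, while the internal stilbene alkene reacts much more slowly.

**Step 7**
Reactants: 13 MOM-protected triarylethylene
Product: 15 triarylethylene triol (E/Z mixture), via tris(trimethylsilyl) ether 14 (not isolated)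
Conditions: TMSOTf (6 equiv), 2,2'-bipyridyl (9 equiv), CH2Cl2, 0 °C to rt; then H2O; chromatography on Et3N-deactivated silica
Reagents that add atoms: none
Why: Silyl triflate/bipyridyl cleavage turns aryl MOM ethers into TMS ethers that hydrolyse on adding water, and because no free protic acid is present the electron-rich alkene is not protonated and the TIPS ethers stay on.

**Step 8**
Reactants: 15 triarylethylene triol
Product: 16 (2S,3S)-tetra-TIPS dihydrobenzofuran
Conditions: IDPi acid (5 mol%, enantiomer giving (2S,3S)-16), CHCl3–cyclohexane 1:1, 4 Å MS, −30 °C, dark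
Reagents that add atoms: none
Why: Proposed new method: catalytic enantioselective protonation/oxa-cyclisation (formal 5-endo hydroalkoxylation) of a triarylethylene, in which the confined strong acid, held through its anion by a hydrogen bond to one ring A phenol, delivers the proton to one face of C3 (setting C3) and the resulting contact ion pair of the quinone-methide-like C2 benzylic cation (stabilised by the 2- and 4-silyloxy groups of ring C) is captured 5-exo by the neighbouring ring A phenol anti to ring B, forming the O1–C2 bond, the furan ring and the trans C2 centre; the competing reversible protonation at C2 gives a diarylmethyl cation with no ring-forming outlet (the ring C oxygens are blocked by TIPS) and only equilibrates the E/Z isomers of 15, so both converge on 16; the closest known reaction types are IDPi-catalysed asymmetric intramolecular hydroalkoxylation of alkenes by aliphatic alcohols and the racemic acid-catalysed cyclisation of 2-hydroxystilbenes to 2-aryl-2,3-dihydrobenzofurans.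

**Step 9**
Reactants: 16 (2S,3S)-tetra-TIPS dihydrobenzofuran
Product: 17 target CNP0136479.1
Conditions: TBAF (4.4 equiv), AcOH (5 equiv), THF, 0 °C to rt, dark; Sephadex LH-20
Reagents that add atoms: none
Why: Fluoride desilylation buffered with acetic acid frees the four phenols without building up the ring C phenoxide that could open the benzylic ether, so neither stereocentre is touched.

**Compound list**
1 | 5-bromobenzene-1,3-diol (5-bromoresorcinol) | Oc1cc(O)cc(Br)c1 | starting material
2 | 2-methoxy-4-vinylphenol (4-vinylguaiacol) | COc1cc(C=C)ccc1O | starting material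
3 | isorhapontigenin, (E)-5-[2-(4-hydroxy-3-methoxyphenyl)ethenyl]benzene-1,3-diol | COc1cc(/C=C/c2cc(O)cc(O)c2)ccc1O | intermediate
4 | (E)-1,3-bis(methoxymethoxy)-5-{2-[3-methoxy-4-(methoxymethoxy)phenyl]ethenyl}benzene | COCOc1ccc(/C=C/c2cc(OCOC)cc(OCOC)c2)cc1OC | intermediate
5 | 1-(3,5-dihydroxyphenyl)ethan-1-one | CC(=O)c1cc(O)cc(O)c1 | starting material
6 | 1-[3,5-bis(triisopropylsilyloxy)phenyl]ethan-1-one | CC(=O)c1cc(O[Si](C(C)C)(C(C)C)C(C)C)cc(O[Si](C(C)C)(C(C)C)C(C)C)c1 | intermediate
7 | 4-bromobenzene-1,3-diol (4-bromoresorcinol) | Oc1ccc(Br)c(O)c1 | starting material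
8 | 1-bromo-2,4-bis(triisopropylsilyloxy)benzene | Brc1ccc(O[Si](C(C)C)(C(C)C)C(C)C)cc1O[Si](C(C)C)(C(C)C)C(C)C | intermediate
9 | aryllithium of 4, lithiated at the ring A carbon between the two OMOM groups (not isolated) | COCOc1ccc(/C=C/c2cc(OCOC)c([Li])c(OCOC)c2)cc1OC | intermediate
10 | arylcerium dichloride from 9 (not isolated) | COCOc1ccc(/C=C/c2cc(OCOC)c([Ce](Cl)Cl)c(OCOC)c2)cc1OC | intermediate
11 | racemic 1-{2,6-bis(methoxymethoxy)-4-[(E)-2-(3-methoxy-4-(methoxymethoxy)phenyl)ethenyl]phenyl}-1-[3,5-bis(triisopropylsilyloxy)phenyl]ethan-1-ol (not isolated) | COCOc1ccc(/C=C/c2cc(OCOC)c(C(C)(O)c3cc(O[Si](C(C)C)(C(C)C)C(C)C)cc(O[Si](C(C)C)(C(C)C)C(C)C)c3)c(OCOC)c2)cc1OC | intermediate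
12 | 2-{1-[3,5-bis(triisopropylsilyloxy)phenyl]ethenyl}-1,3-bis(methoxymethoxy)-5-{(E)-2-[3-methoxy-4-(methoxymethoxy)phenyl]ethenyl}benzene | COCOc1ccc(/C=C/c2cc(OCOC)c(C(=C)c3cc(O[Si](C(C)C)(C(C)C)C(C)C)cc(O[Si](C(C)C)(C(C)C)C(C)C)c3)c(OCOC)c2)cc1OC | intermediate
13 | 2-{1-[3,5-bis(triisopropylsilyloxy)phenyl]-2-[2,4-bis(triisopropylsilyloxy)phenyl]ethenyl}-1,3-bis(methoxymethoxy)-5-{(E)-2-[3-methoxy-4-(methoxymethoxy)phenyl]ethenyl}benzene (E/Z mixture at the triaryl alkene) | COCOc1ccc(/C=C/c2cc(OCOC)c(C(=Cc3ccc(O[Si](C(C)C)(C(C)C)C(C)C)cc3O[Si](C(C)C)(C(C)C)C(C)C)c3cc(O[Si](C(C)C)(C(C)C)C(C)C)cc(O[Si](C(C)C)(C(C)C)C(C)C)c3)c(OCOC)c2)cc1OC | intermediate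
14 | tris(trimethylsilyl) ether of 15 (not isolated) | COc1cc(/C=C/c2cc(O[Si](C)(C)C)c(C(=Cc3ccc(O[Si](C(C)C)(C(C)C)C(C)C)cc3O[Si](C(C)C)(C(C)C)C(C)C)c3cc(O[Si](C(C)C)(C(C)C)C(C)C)cc(O[Si](C(C)C)(C(C)C)C(C)C)c3)c(O[Si](C)(C)C)c2)ccc1O[Si](C)(C)C | intermediate
15 | 2-{1-[3,5-bis(triisopropylsilyloxy)phenyl]-2-[2,4-bis(triisopropylsilyloxy)phenyl]ethenyl}-5-[(E)-2-(4-hydroxy-3-methoxyphenyl)ethenyl]benzene-1,3-diol (E/Z mixture at the triaryl alkene) | COc1cc(/C=C/c2cc(O)c(C(=Cc3ccc(O[Si](C(C)C)(C(C)C)C(C)C)cc3O[Si](C(C)C)(C(C)C)C(C)C)c3cc(O[Si](C(C)C)(C(C)C)C(C)C)cc(O[Si](C(C)C)(C(C)C)C(C)C)c3)c(O)c2)ccc1O | intermediate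
16 | (2S,3S)-2-[2,4-bis(triisopropylsilyloxy)phenyl]-3-[3,5-bis(triisopropylsilyloxy)phenyl]-6-[(E)-2-(4-hydroxy-3-methoxyphenyl)ethenyl]-2,3-dihydro-1-benzofuran-4-ol | COc1cc(/C=C/c2cc(O)c3c(c2)O[C@H](c2ccc(O[Si](C(C)C)(C(C)C)C(C)C)cc2O[Si](C(C)C)(C(C)C)C(C)C)[C@H]3c2cc(O[Si](C(C)C)(C(C)C)C(C)C)cc(O[Si](C(C)C)(C(C)C)C(C)C)c2)ccc1O | intermediate
17 | (2S,3S)-2-(2,4-dihydroxyphenyl)-3-(3,5-dihydroxyphenyl)-6-[(E)-2-(4-hydroxy-3-methoxyphenyl)ethenyl]-2,3-dihydro-1-benzofuran-4-ol (CNP0136479.1) | COc1cc(/C=C/c2cc(O)c3c(c2)O[C@H](c2ccc(O)cc2O)[C@H]3c2cc(O)cc(O)c2)ccc1O | target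

**Step count**
Total steps: 9. Longest linear sequence: 7 (steps 1, 2, 5, 6, 7, 8, 9).

**Steps most likely to fail, with fallbacks**

Step 8 (the proposed new reaction). The risks are low enantioselectivity, slow productive protonation at C3, or erosion of ee if 16 re-ionises. The fallback sets out from 15 and comes back at 16. Triol 15 is cyclised with an achiral acid (diphenyl phosphate, 10 mol%, CH2Cl2, 0 °C), the known acid-catalysed closure of 2-hydroxystilbenes, which gives the racemic trans product. The unwanted (2R,3R)-enantiomer F5 is then removed by preparative chiral supercritical-fluid chromatography on an amylose tris(3,5-dimethylphenylcarbamate) phase, leaving 16.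

Step 5 (lithiation of a stilbene-bearing arene and addition of a hindered aryl metal to an enolisable ketone, then dehydration). The risks are carbolithiation of the stilbene, enolisation of 6, and cation-derived side products during dehydration. The fallback sets out from 4 and 6 and comes back at 12. Aryllithium 9 is quenched with I2 to give the aryl iodide F1, and ketone 6 is condensed with tosylhydrazide (MeOH, 60 °C) to the N-tosylhydrazone F2. A palladium-catalysed hydrazone cross-coupling of F1 with F2 (Pd2(dba)3, XPhos, LiOt-Bu, dioxane, 100 °C; carbene migratory insertion then β-hydride elimination) gives 12 directly, with no carbonyl addition and no dehydration.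

Step 6 (Heck reaction of a hindered alkene with an ortho-silyloxy, electron-rich bromide in the presence of a second alkene). The risks are low conversion and arylation of the stilbene. The fallback sets out from 6 and 8 and comes back at 13. Ketone 6 is α-arylated with 8 (Pd(OAc)2, XPhos, K3PO4, toluene, 90 °C) to the deoxybenzoin F3, with no alkene present. Arylcerium dichloride 10, made from 4 as in step 5, adds to F3 to give the tertiary alcohol F4, and Burgess dehydration, which can only use the benzylic CH2 hydrogens, gives 13.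

**Further compounds**
F1 | step 5 | 2-iodo-1,3-bis(methoxymethoxy)-5-{(E)-2-[3-methoxy-4-(methoxymethoxy)phenyl]ethenyl}benzene | COCOc1ccc(/C=C/c2cc(OCOC)c(I)c(OCOC)c2)cc1OC
F2 | step 5 | N'-{1-[3,5-bis(triisopropylsilyloxy)phenyl]ethylidene}-4-methylbenzenesulfonohydrazide | CC(=NNS(=O)(=O)c1ccc(C)cc1)c1cc(O[Si](C(C)C)(C(C)C)C(C)C)cc(O[Si](C(C)C)(C(C)C)C(C)C)c1
F3 | step 6 | 1-[3,5-bis(triisopropylsilyloxy)phenyl]-2-[2,4-bis(triisopropylsilyloxy)phenyl]ethan-1-one | O=C(Cc1ccc(O[Si](C(C)C)(C(C)C)C(C)C)cc1O[Si](C(C)C)(C(C)C)C(C)C)c1cc(O[Si](C(C)C)(C(C)C)C(C)C)cc(O[Si](C(C)C)(C(C)C)C(C)C)c1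
F4 | step 6 | racemic 1-{2,6-bis(methoxymethoxy)-4-[(E)-2-(3-methoxy-4-(methoxymethoxy)phenyl)ethenyl]phenyl}-1-[3,5-bis(triisopropylsilyloxy)phenyl]-2-[2,4-bis(triisopropylsilyloxy)phenyl]ethan-1-ol | COCOc1ccc(/C=C/c2cc(OCOC)c(C(O)(Cc3ccc(O[Si](C(C)C)(C(C)C)C(C)C)cc3O[Si](C(C)C)(C(C)C)C(C)C)c3cc(O[Si](C(C)C)(C(C)C)C(C)C)cc(O[Si](C(C)C)(C(C)C)C(C)C)c3)c(OCOC)c2)cc1OC
F5 | step 8 | (2R,3R)-enantiomer of 16 | COc1cc(/C=C/c2cc(O)c3c(c2)O[C@@H](c2ccc(O[Si](C(C)C)(C(C)C)C(C)C)cc2O[Si](C(C)C)(C(C)C)C(C)C)[C@@H]3c2cc(O[Si](C(C)C)(C(C)C)C(C)C)cc(O[Si](C(C)C)(C(C)C)C(C)C)c2)ccc1O
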